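## The problem

Germacrane numbering is used throughout: C1=C10 is the enal olefin with the formyl carbon C14 on C10, C2 and C3 are the CH2CH2 bridge, C4=C5 carries the acetoxymethyl carbon C15 on C4, C6 is the lactone O–CH, C7 the ring-fusion CH, C8 the acyloxy CH, C9 a CH2, and C11(=C13)–C12 the methylene lactone.

The target is a ten-membered carbocycle (C1–C10) trans-fused at C6/C7 to an α-methylene-γ-butyrolactone. Both ring olefins are trisubstituted and ring-cis (C2 cis to C9, C3 cis to C6), so their geometry has to be fixed before the ring is closed. Three contiguous stereocentres (6R, 7R, 8R) lie on one flank of the ring; the fourth (2S) belongs to the 2-methylbutanoate and can be bought. A control chain is available: C8 can be set by a catalyst, C7 by C8 through a chelated enolate alkylation, and C6 by C7 and C8 in a carbonyl addition. The methylene lactone and the enal are Michael acceptors, the C15 acetate is allylic, the 8-O-acyl group sits next to the lactone (base invites translactonisation to the 8,12-olide), and the 2-methylbutanoate can epimerise. All of these must therefore appear late and under non-basic conditions. The enabling feature is that C6 is an allylic carbinol carbon whose neighbour C5 is the vinylic CH of C4=C5, cis to C3. A C5 alkenyl metal derived from an iodoalkene (iodine cis to C3) can add to a C6 aldehyde, closing the carbocycle and creating the lactone carbinol in one bond.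

## Retrosynthesis

**End game (36 back to 30).** The C15 acetate, the C8 (S)-2-methylbutanoate (from acid 33) and the C14 aldehyde are removed from 36 in turn (35, 34, 32, 31). This leads to methylene lactone 30, in which C15 is a PMB ether and C8 and C14 are TBS ethers. No skeletal bond is cut. Keeping C14 as a silyl ether rather than an acetal lets one fluoride step free both C8–OH and C14–OH, after which MnO2 touches only the allylic one. The forward steps must be non-basic so that neither the acyl group nor the lactone migrates.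

**C11=C13 (30 back to 27).** The exocyclic methylene is cut to the saturated lactone 27 through Mannich base 28. This is preferred over carrying an acrylate through ring closure, because a C7 centre that is both α to an aldehyde and allylic to an acrylate would not keep its configuration. The forward step is an enolate aminomethylation–elimination on a lactone with no other acidic site.

**C12–O (27 back to 24).** Opening the lactone gives hydroxy tert-butyl ester 24. The tert-butyl ester is the only ester that stays open through the enolate and hydride steps of the fragment synthesis; the price is a dedicated cleavage and lactonisation step later.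

**C5–C6, the ring (24 back to 23).** The ten-membered ring is cut between the vinylic C5 and the carbinol C6, giving iodoalkene aldehyde 23. The neighbouring cuts are less attractive. C3–C4 or C2–C3 closures create no stereocentre but need a further C–C step for C5–C6. A macrolactonisation does not address the carbocycle at all. The precursor 23 is acyclic, with both olefin geometries and two stereocentres already installed. The forward reaction has to close a ten-membered ring and choose the correct face of the aldehyde.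

**C1=C10 (23 back to 19 and 8).** The chain is cut at the enal olefin into phosphonate 19 and aldehyde 8; enoate 20, allylic alcohol 21 and silyl ether 22 lie on the forward path. An α-alkyl phosphonoacetate with an unbranched aldehyde gives the ester trans to C2, which is the ring-cis geometry. A Wittig reaction on a C10 ketone would put C2 cis to C14 instead. The cut is convergent and halves the problem.

**C9–C10 (19 back to 16 and 17).** The phosphonate is cut to primary alcohol 16 (through triflate 18) and triethyl phosphonoacetate 17. The C8 carbinol is already present, so no stereocentre is made in this bond, in contrast to an addition of a C9 nucleophile to a C8 aldehyde.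

**C7–C11 and the stereocentres (16 back to 12, then 10 and 11, then 9).** Protecting-group and oxidation-state changes (15, 14, 13) lead back to hydroxy diester 12. Cutting C7–C11 gives β-hydroxy ester 10 and tert-butyl bromoacetate 11. The chelated dianion alkylation gives the 7,8-anti relationship that the target needs, from a single catalyst-set centre. An aldol construction of C7–C8 would need an anti-selective auxiliary and a β,γ-unsaturated or phosphonate-bearing aldehyde. Compound 10 comes from commercial keto ester 9 by asymmetric hydrogenation.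

**C3–C4 (8 back to 7, then 2 and 3, then 1).** Aldehyde 8 is unmasked from dioxolane 7. Cutting C3–C4 leads to PMB propargyl ether 2 (from propargyl alcohol 1) and bromide 3 (through Grignard reagent 4, alkylcopper 5 and alkenylcopper 6). A syn carbometalation of the propargylic ether places iodine cis to C3. The anti carbomagnesiation of the free alcohol would give the wrong isomer, and methyl carboalumination cannot be extended to a functionalised chain.

## Roads not taken

**Alternative 1:** The cut is at C7–C8 and C11–C13 on the lactone. In the forward step, a 2-lithio-1,3-dithiane carrying C9 to C3 adds to C7 of butenolide A2 anti to the C6 substituent, and the enolate is trapped with Eschenmoser's salt to give A1.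
- Merits: three components are joined in one flask, C7 is set from a chiral-pool centre by a dependable anti addition, and the lactone and the methylene precursor are present from the start.
- Weak points: C8 arrives as a dithioketal and must later be unmasked and reduced with control from C7. In A1 the carbocycle is still open and C5 is only a silyloxymethyl group, so the ring and the C4=C5 olefin must be made together, and nothing in A1 fixes the geometry of that trisubstituted ring-cis olefin. Dithiane removal next to a diene and a tertiary amine is delicate.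
- Comparison: this road is better for the lactone (no separate lactonisation or enolisation) and for the 6,7-trans relationship, which comes from substrate-controlled conjugate addition, not from a macrocyclisation. The chosen plan sets against this that both olefin geometries are fixed in open-chain precursors, that C8 is set by a catalyst, and that ring closure and C6 creation coincide.

**Alternative 2:** The cut is at C11–C12 and C12–O. In the forward step, the macrocyclic homopropargylic alcohol A4 (C6–OH, C7–C≡CH) is cyclocarbonylated with PdCl2, SnCl2, PPh3 and CO to give methylene lactone A3.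
- Merits: the lactone carbonyl, the ring and the exocyclic methylene come from one late step. No lactone enolate is needed, so the C8 ester and the enal can already be present and the end game shrinks to desilylation and acetylation at C15.
- Weak points: the ten-membered ring of A4 must still be built. Its most direct precursor is a C6 aldehyde with an α-ethynyl C7 centre, which is prone to epimerisation and allene formation. The Lewis-acidic carbonylation medium also meets an allylic carbinol, an allylic silyl ether and an enal in a strained diene.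
- Comparison: for the end game this road is clearly shorter than lactonisation plus two-step methylenation, and it needs no protecting group at C8. The chosen plan sets against this a robust CH2CO2tBu group at C7 during aldehyde formation and ring closure, and routine enolate methylenation of a trans-fused lactone. Alternative 2 postpones the ring problem; it does not solve it.

**Alternative 3:** The cut is at C3–C4. In the forward step, the terminal vinyl group (C2=C3) of lactone A6 is hydroborated with 9-BBN, and Pd(dppf)Cl2 with Cs2CO3 couples the C3 borane with the C4 iodoalkene to give A5.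
- Merits: the lactone and all three ring stereocentres exist before macrocyclisation, so the ring closure makes no stereocentre, and the sp3–sp2 coupling retains the iodoalkene geometry.
- Weak points: the vinyl group of A6 is conjugated to C1=C10, so hydroboration must select the homoallylic over the allylic borane without disturbing that olefin. An alkylpalladium with β-hydrogens has to close a strained ten-membered ring at high dilution. C5–C6 still has to be made beforehand in a separate intermolecular addition.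
- Comparison: this road is better at separating stereocontrol from ring closure, since an intermolecular addition or the lactone itself is a more dependable control element than a macrocyclic transition state. The chosen plan sets against this one fewer skeletal bond-forming operation, no diene hydroboration, and a closure mode (alkenyl addition to an aldehyde) with stronger medium-ring precedent.

Key step: step 15

Assumption: RuCl2[(R)-BINAP] is taken to give the 3S alcohol 10, as it does with other 4-heteroatom-substituted acetoacetates; if the sense were reversed for this substrate, the (S)-ligand would be used.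

## Route

Step 1
Reactants: 1 prop-2-yn-1-ol
Product: 2 1-methoxy-4-[(prop-2-yn-1-yloxy)methyl]benzene
Conditions: NaH, 4-methoxybenzyl chloride, Bu4NI (cat.), THF/DMF, 0 → 25 °C
Reagents that add atoms: 4-methoxybenzyl chloride, COc1ccc(CCl)cc1
Why: Williamson etherification; the hydroxyl is far more acidic than the alkyne C–H, so only the alkoxide is alkylated.

Step 2
Reactants: 2 1-methoxy-4-[(prop-2-yn-1-yloxy)methyl]benzene; 3 2-(2-bromoethyl)-1,3-dioxolane
Product: 7 2-[(3E)-4-iodo-3-{[(4-methoxyphenyl)methoxy]methyl}but-3-en-1-yl]-1,3-dioxolane, via Grignard reagent 4 (not isolated), via alkylcopper 5 (not isolated), via alkenylcopper 6 (not isolated)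
Conditions: 3, Mg, THF, 25 °C; CuBr·SMe2, THF, −40 °C; 2, −40 → −15 °C; I2, −40 → 0 °C
Reagents that add atoms: iodine, II
Why: Normant carbocupration: the alkylcopper adds syn across the alkyne, in THF with the alkyl group on the internal carbon of the propargylic ether and copper on the terminus. Iodinolysis with retention leaves iodine cis to the new C3 chain and trans to C15, the ring-cis geometry of C4=C5.

Step 3
Reactants: 7 2-[(3E)-4-iodo-3-{[(4-methoxyphenyl)methoxy]methyl}but-3-en-1-yl]-1,3-dioxolane
Product: 8 (4E)-5-iodo-4-{[(4-methoxyphenyl)methoxy]methyl}pent-4-enal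
Conditions: 1 M HCl, THF, 40 °C
Reagents that add atoms: water, O
Why: Acid-catalysed acetal hydrolysis; the PMB ether and the iodoalkene tolerate dilute aqueous acid.

Step 4
Reactants: 9 ethyl 4-(benzyloxy)-3-oxobutanoate
Product: 10 ethyl (3S)-4-(benzyloxy)-3-hydroxybutanoate
Conditions: RuCl2[(R)-BINAP] (cat.), H2 (50 atm), EtOH, 100 °C
Reagents that add atoms: none
Why: Noyori asymmetric hydrogenation of a β-keto ester; the ester-chelated divalent ruthenium hydride delivers hydrogen to one carbonyl face and sets C8.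

Step 5
Reactants: 10 ethyl (3S)-4-(benzyloxy)-3-hydroxybutanoate; 11 tert-butyl bromoacetate
Product: 12 4-tert-butyl 1-ethyl (2R)-2-[(1S)-2-(benzyloxy)-1-hydroxyethyl]butanedioate
Conditions: LDA (2.2 equiv), THF, −78 → −20 °C; 11, DMPU, −78 → −20 °C; aq NH4Cl
Reagents that add atoms: none
Why: Fráter–Seebach alkylation: the chelated dilithio alkoxide–enolate is alkylated on the face away from the C9 substituent, setting C7 anti to the C8 oxygen. The hindered tert-butyl ester resists attack by the alkoxide.

Step 6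
Reactants: 12 4-tert-butyl 1-ethyl (2R)-2-[(1S)-2-(benzyloxy)-1-hydroxyethyl]butanedioate
Product: 13 4-tert-butyl 1-ethyl (2R)-2-[(1S)-2-(benzyloxy)-1-[(tert-butyldimethylsilyl)oxy]ethyl]butanedioate
Conditions: TBSOTf, 2,6-lutidine, CH2Cl2, −78 → 0 °C
Reagents that add atoms: tert-butyldimethylsilyl trifluoromethanesulfonate, CC(C)(C)[Si](C)(C)OS(=O)(=O)C(F)(F)F
Why: Silylation of a hindered β-hydroxy ester with the silyl triflate under buffered conditions; this blocks retro-aldol and lactonisation pathways.

Step 7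
Reactants: 13 4-tert-butyl 1-ethyl (2R)-2-[(1S)-2-(benzyloxy)-1-[(tert-butyldimethylsilyl)oxy]ethyl]butanedioate
Product: 14 tert-butyl (3S,4S)-5-(benzyloxy)-4-[(tert-butyldimethylsilyl)oxy]-3-(hydroxymethyl)pentanoate
Conditions: LiBH4, MeOH (1 equiv), THF, 0 → 25 °C
Reagents that add atoms: none
Why: Chemoselective borohydride reduction of the ethyl ester beside the tert-butyl ester; γ-hydroxy tert-butyl esters of this kind are stable in the absence of acid.

Step 8
Reactants: 14 tert-butyl (3S,4S)-5-(benzyloxy)-4-[(tert-butyldimethylsilyl)oxy]-3-(hydroxymethyl)pentanoate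
Product: 15 tert-butyl (3S,4S)-5-(benzyloxy)-4-[(tert-butyldimethylsilyl)oxy]-3-{[(triethylsilyl)oxy]methyl}pentanoate
Conditions: TESCl, imidazole, CH2Cl2, 0 °C
Reagents that add atoms: chlorotriethylsilane, CC[Si](Cl)(CC)CC
Why: Standard silylation; the primary triethylsilyl ether is chosen because it can later be oxidised directly to the C6 aldehyde.

Step 9
Reactants: 15 tert-butyl (3S,4S)-5-(benzyloxy)-4-[(tert-butyldimethylsilyl)oxy]-3-{[(triethylsilyl)oxy]methyl}pentanoate
Product: 16 tert-butyl (3S,4S)-4-[(tert-butyldimethylsilyl)oxy]-5-hydroxy-3-{[(triethylsilyl)oxy]methyl}pentanoate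
Conditions: H2 (1 atm), 10% Pd/C, EtOAc, 25 °C
Reagents that add atoms: none
Why: Hydrogenolysis of the benzyl ether; no olefin is present yet, and the silyl ethers and tert-butyl ester are inert in a neutral aprotic solvent.

Step 10
Reactants: 16 tert-butyl (3S,4S)-4-[(tert-butyldimethylsilyl)oxy]-5-hydroxy-3-{[(triethylsilyl)oxy]methyl}pentanoate; 17 ethyl 2-(diethoxyphosphoryl)acetate
Product: 19 7-tert-butyl 1-ethyl (4R,5S)-4-[(tert-butyldimethylsilyl)oxy]-2-(diethoxyphosphoryl)-5-{[(triethylsilyl)oxy]methyl}heptanedioate (both epimers at C2), via triflate 18 (not isolated)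
Conditions: Tf2O, 2,6-lutidine, CH2Cl2, −78 °C; then NaCH(CO2Et)P(O)(OEt)2 (from 17 and NaH, 3 equiv), THF, −78 → 0 °C
Reagents that add atoms: none
Why: SN2 alkylation of the soft phosphonoacetate carbanion by a primary triflate, which reacts at low temperature where a β-silyloxy iodide would not. Excess nucleophile suppresses dialkylation, and the C10 configuration is lost in the next step.

Step 11
Reactants: 19 7-tert-butyl 1-ethyl (4R,5S)-4-[(tert-butyldimethylsilyl)oxy]-2-(diethoxyphosphoryl)-5-{[(triethylsilyl)oxy]methyl}heptanedioate; 8 (4E)-5-iodo-4-{[(4-methoxyphenyl)methoxy]methyl}pent-4-enal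
Product: 20 7-tert-butyl 1-ethyl (2E,4R,5S)-4-[(tert-butyldimethylsilyl)oxy]-2-[(4E)-5-iodo-4-{[(4-methoxyphenyl)methoxy]methyl}pent-4-en-1-ylidene]-5-{[(triethylsilyl)oxy]methyl}heptanedioate
Conditions: NaH, THF, 0 °C; then 8, 0 → 25 °C
Reagents that add atoms: none
Why: Horner–Wadsworth–Emmons olefination; an α-alkyl phosphonoacetate and an unbranched aldehyde equilibrate to the oxaphosphetane that gives the E enoate. The ester ends trans to C2, so C2 and C9 are cis as the ring requires.

Step 12
Reactants: 20 7-tert-butyl 1-ethyl (2E,4R,5S)-4-[(tert-butyldimethylsilyl)oxy]-2-[(4E)-5-iodo-4-{[(4-methoxyphenyl)methoxy]methyl}pent-4-en-1-ylidene]-5-{[(triethylsilyl)oxy]methyl}heptanedioate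
Product: 21 tert-butyl (3S,4R,6E,10E)-4-[(tert-butyldimethylsilyl)oxy]-6-(hydroxymethyl)-11-iodo-10-{[(4-methoxyphenyl)methoxy]methyl}-3-{[(triethylsilyl)oxy]methyl}undeca-6,10-dienoate
Conditions: DIBAL-H (2.5 equiv), CH2Cl2, −78 °C; Rochelle salt
Reagents that add atoms: none
Why: 1,2-Reduction of the conjugated ethyl ester with an aluminium hydride at −78 °C, where the hindered tert-butyl ester and the iodoalkene should stay untouched.

Step 13
Reactants: 21 tert-butyl (3S,4R,6E,10E)-4-[(tert-butyldimethylsilyl)oxy]-6-(hydroxymethyl)-11-iodo-10-{[(4-methoxyphenyl)methoxy]methyl}-3-{[(triethylsilyl)oxy]methyl}undeca-6,10-dienoate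
Product: 22 tert-butyl (3S,4R,6E,10E)-4-[(tert-butyldimethylsilyl)oxy]-6-{[(tert-butyldimethylsilyl)oxy]methyl}-11-iodo-10-{[(4-methoxyphenyl)methoxy]methyl}-3-{[(triethylsilyl)oxy]methyl}undeca-6,10-dienoate
Conditions: TBSCl, imidazole, DMF, 25 °C
Reagents that add atoms: tert-butyldimethylsilyl chloride, CC(C)(C)[Si](C)(C)Cl
Why: Standard silylation of the primary allylic alcohol; C14 is held at the alcohol level so that it cannot compete with the C6 aldehyde in the ring closure.

Step 14
Reactants: 22 tert-butyl (3S,4R,6E,10E)-4-[(tert-butyldimethylsilyl)oxy]-6-{[(tert-butyldimethylsilyl)oxy]methyl}-11-iodo-10-{[(4-methoxyphenyl)methoxy]methyl}-3-{[(triethylsilyl)oxy]methyl}undeca-6,10-dienoate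
Product: 23 tert-butyl (3R,4R,6E,10E)-4-[(tert-butyldimethylsilyl)oxy]-6-{[(tert-butyldimethylsilyl)oxy]methyl}-3-formyl-11-iodo-10-{[(4-methoxyphenyl)methoxy]methyl}undeca-6,10-dienoate
Conditions: (COCl)2, DMSO, CH2Cl2, −78 → −35 °C; iPr2NEt, −78 → −20 °C
Reagents that add atoms: none
Why: Swern oxidation applied directly to the primary triethylsilyl ether: the chlorosulfonium reagent cleaves the TES ether selectively (TBS ethers stay) and the alkoxysulfonium ion collapses to the aldehyde. The free γ-hydroxy ester is never formed, and the hindered amine and cold work-up protect C7.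

Step 15
Reactants: 23 tert-butyl (3R,4R,6E,10E)-4-[(tert-butyldimethylsilyl)oxy]-6-{[(tert-butyldimethylsilyl)oxy]methyl}-3-formyl-11-iodo-10-{[(4-methoxyphenyl)methoxy]methyl}undeca-6,10-dienoate
Product: 24 tert-butyl 2-[(1S,2R,3E,7E,10R)-10-[(tert-butyldimethylsilyl)oxy]-8-{[(tert-butyldimethylsilyl)oxy]methyl}-2-hydroxy-4-{[(4-methoxyphenyl)methoxy]methyl}cyclodeca-3,7-dien-1-yl]acetate (ring C1 = C7, ring C2 = C6, ring C10 = C8 of the germacrane numbering)
Conditions: CrCl2 (12 equiv), NiCl2 (0.2 equiv), degassed DMSO/THF, 25 °C, slow addition to 0.003 M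
Reagents that add atoms: none
Why: Nozaki–Hiyama–Kishi reaction: zerovalent nickel, formed from NiCl2 by divalent chromium, inserts into the C5–I bond with retention, the alkenyl group passes to trivalent chromium, and the alkenylchromium adds to the C6 aldehyde. The closest known reaction type is the intramolecular closure of iodoalkene aldehydes to medium-ring allylic alcohols. The ten-membered carbocycle closes through the single C5–C6 bond in a 10-exo-trig addition to the carbonyl group. The new C6 centre is controlled by C7: Felkin–Anh attack anti to the C8 branch, reinforced by the 1,3-anti preference of the C8 silyloxy group (the C7 and C8 substituents are anti), should give the 6R alcohol with oxygen trans to C8 across C6–C7, the trans-lactone relationship. The step needs chemoselectivity, retention of both olefin geometries, and cyclisation in preference to oligomerisation. Esters, silyl ethers and the PMB ether are inert to alkenylchromium, and alkenylchromium species hold their configuration. Both trisubstituted olefins are already ring-cis, which folds the chain and brings C5 near C6, and slow addition keeps the substrate dilute. The neutral medium spares the epimerisable C7 centre and leaves the tert-butyl ester open.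

Step 16
Reactants: 24 tert-butyl 2-[(1S,2R,3E,7E,10R)-10-[(tert-butyldimethylsilyl)oxy]-8-{[(tert-butyldimethylsilyl)oxy]methyl}-2-hydroxy-4-{[(4-methoxyphenyl)methoxy]methyl}cyclodeca-3,7-dien-1-yl]acetate
Product: 27 (3aS,4R,6E,10E,11aR)-4-[(tert-butyldimethylsilyl)oxy]-6-{[(tert-butyldimethylsilyl)oxy]methyl}-10-{[(4-methoxyphenyl)methoxy]methyl}-3a,4,5,8,9,11a-hexahydrocyclodeca[b]furan-2(3H)-one, via bis(trimethylsilyl) derivative 25 (not isolated), via hydroxy acid 26 (not isolated)
Conditions: TMSOTf, 2,6-lutidine, CH2Cl2, 0 → 25 °C; 10% aq citric acid, THF, 25 °C; then PPTS (cat.), CH2Cl2, 25 °C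
Reagents that add atoms: none
Why: The silyl triflate turns the tert-butyl ester into a silyl ester with loss of isobutene under buffered aprotic conditions and caps the C6 hydroxyl. Mild aqueous acid frees the γ-hydroxy acid, which lactonises by acyl substitution without breaking the C6–O bond, so the C6 configuration is retained.

Step 17
Reactants: 27 (3aS,4R,6E,10E,11aR)-4-[(tert-butyldimethylsilyl)oxy]-6-{[(tert-butyldimethylsilyl)oxy]methyl}-10-{[(4-methoxyphenyl)methoxy]methyl}-3a,4,5,8,9,11a-hexahydrocyclodeca[b]furan-2(3H)-one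
Product: 28 (3aS,4R,6E,10E,11aR)-4-[(tert-butyldimethylsilyl)oxy]-6-{[(tert-butyldimethylsilyl)oxy]methyl}-3-[(dimethylamino)methyl]-10-{[(4-methoxyphenyl)methoxy]methyl}-3a,4,5,8,9,11a-hexahydrocyclodeca[b]furan-2(3H)-one (C3 configuration inconsequential)
Conditions: LiHMDS, THF, −78 °C; CH2=NMe2+ I−, −78 → 0 °C
Reagents that add atoms: Eschenmoser's salt (N,N-dimethylmethyleneiminium iodide), C=[N+](C)C.[I-]
Why: Mannich reaction of the lactone lithium enolate with the iminium salt; C11 is the only enolisable position, and the new centre disappears in the next step.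

Step 18
Reactants: 28 (3aS,4R,6E,10E,11aR)-4-[(tert-butyldimethylsilyl)oxy]-6-{[(tert-butyldimethylsilyl)oxy]methyl}-3-[(dimethylamino)methyl]-10-{[(4-methoxyphenyl)methoxy]methyl}-3a,4,5,8,9,11a-hexahydrocyclodeca[b]furan-2(3H)-one
Product: 30 (3aS,4R,6E,10E,11aR)-4-[(tert-butyldimethylsilyl)oxy]-6-{[(tert-butyldimethylsilyl)oxy]methyl}-10-{[(4-methoxyphenyl)methoxy]methyl}-3-methylidene-3a,4,5,8,9,11a-hexahydrocyclodeca[b]furan-2(3H)-one, via ammonium iodide 29 (not isolated)
Conditions: MeI, MeOH, 25 °C; then NaHCO3 (aq), EtOAc, 25 °C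
Reagents that add atoms: none
Why: Quaternisation of the amine followed by base-induced β-elimination (Hofmann type, E1cB through the lactone enolate) gives the exocyclic methylene group under very mild base.

Step 19
Reactants: 30 (3aS,4R,6E,10E,11aR)-4-[(tert-butyldimethylsilyl)oxy]-6-{[(tert-butyldimethylsilyl)oxy]methyl}-10-{[(4-methoxyphenyl)methoxy]methyl}-3-methylidene-3a,4,5,8,9,11a-hexahydrocyclodeca[b]furan-2(3H)-one
Product: 31 (3aR,4R,6E,10E,11aR)-4-hydroxy-6-(hydroxymethyl)-10-{[(4-methoxyphenyl)methoxy]methyl}-3-methylidene-3a,4,5,8,9,11a-hexahydrocyclodeca[b]furan-2(3H)-one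
Conditions: HF·pyridine, pyridine, THF, 0 → 25 °C
Reagents that add atoms: none
Why: Fluoride-mediated desilylation of both TBS ethers under weakly acidic conditions, which avoids the alkoxide that would trigger translactonisation to the 8,12-olide or conjugate addition.

Step 20
Reactants: 31 (3aR,4R,6E,10E,11aR)-4-hydroxy-6-(hydroxymethyl)-10-{[(4-methoxyphenyl)methoxy]methyl}-3-methylidene-3a,4,5,8,9,11a-hexahydrocyclodeca[b]furan-2(3H)-one
Product: 32 (3aR,4R,6E,10E,11aR)-4-hydroxy-10-{[(4-methoxyphenyl)methoxy]methyl}-3-methylidene-2-oxo-2,3,3a,4,5,8,9,11a-octahydrocyclodeca[b]furan-6-carbaldehyde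
Conditions: MnO2 (activated), CH2Cl2, 25 °C
Reagents that add atoms: none
Why: Allylic oxidation with MnO2 takes only the primary allylic C14 alcohol; the secondary C8 carbinol is not allylic and stays, and the enal keeps its geometry (formyl trans to C2).

Step 21
Reactants: 32 (3aR,4R,6E,10E,11aR)-4-hydroxy-10-{[(4-methoxyphenyl)methoxy]methyl}-3-methylidene-2-oxo-2,3,3a,4,5,8,9,11a-octahydrocyclodeca[b]furan-6-carbaldehyde; 33 (2S)-2-methylbutanoic acid
Product: 34 (3aR,4R,6E,10E,11aR)-6-formyl-10-{[(4-methoxyphenyl)methoxy]methyl}-3-methylidene-2-oxo-2,3,3a,4,5,8,9,11a-octahydrocyclodeca[b]furan-4-yl (2S)-2-methylbutanoate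
Conditions: DCC, DMAP (cat.), CH2Cl2, 0 → 25 °C
Reagents that add atoms: none
Why: Steglich esterification; acyl transfer through the acylpyridinium ion at low temperature should keep the α-centre of the acid, and the C8 carbinol reacts with retention because its C–O bond is not broken.

Step 22
Reactants: 34 (3aR,4R,6E,10E,11aR)-6-formyl-10-{[(4-methoxyphenyl)methoxy]methyl}-3-methylidene-2-oxo-2,3,3a,4,5,8,9,11a-octahydrocyclodeca[b]furan-4-yl (2S)-2-methylbutanoate
Product: 35 (3aR,4R,6E,10E,11aR)-6-formyl-10-(hydroxymethyl)-3-methylidene-2-oxo-2,3,3a,4,5,8,9,11a-octahydrocyclodeca[b]furan-4-yl (2S)-2-methylbutanoate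
Conditions: DDQ, CH2Cl2/pH 7 buffer (10:1), 0 °C
Reagents that add atoms: none
Why: Oxidative cleavage of the PMB ether by hydride abstraction and hydrolysis of the oxocarbenium ion; the esters, enal and methylene lactone are inert to DDQ in buffered medium.

Step 23
Reactants: 35 (3aR,4R,6E,10E,11aR)-6-formyl-10-(hydroxymethyl)-3-methylidene-2-oxo-2,3,3a,4,5,8,9,11a-octahydrocyclodeca[b]furan-4-yl (2S)-2-methylbutanoate
Product: 36 [(3aR,4R,6E,10E,11aR)-10-(acetoxymethyl)-6-formyl-3-methylidene-2-oxo-2,3,3a,4,5,8,9,11a-octahydrocyclodeca[b]furan-4-yl] (2S)-2-methylbutanoate (CNP0230988.9)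
Conditions: Ac2O, pyridine, DMAP (cat.), CH2Cl2, 0 °C
Reagents that add atoms: acetic anhydride, CC(=O)OC(C)=O
Why: Acetylation of the primary allylic alcohol under mild amine catalysis; no other hydroxyl remains.

## Compound list

1 | prop-2-yn-1-ol | C#CCO | starting material
2 | 1-methoxy-4-[(prop-2-yn-1-yloxy)methyl]benzene | C#CCOCc1ccc(OC)cc1 | intermediate
3 | 2-(2-bromoethyl)-1,3-dioxolane | BrCCC1OCCO1 | starting material
4 | [2-(1,3-dioxolan-2-yl)ethyl]magnesium bromide | Br[Mg]CCC1OCCO1 | intermediate
5 | [2-(1,3-dioxolan-2-yl)ethyl]copper (MgBr2 complex) | [Cu]CCC1OCCO1 | intermediate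
6 | [(1E)-4-(1,3-dioxolan-2-yl)-2-{[(4-methoxyphenyl)methoxy]methyl}but-1-en-1-yl]copper | [Cu]/C=C(/COCc1ccc(OC)cc1)CCC1OCCO1 | intermediate
7 | 2-[(3E)-4-iodo-3-{[(4-methoxyphenyl)methoxy]methyl}but-3-en-1-yl]-1,3-dioxolane | I/C=C(/COCc1ccc(OC)cc1)CCC1OCCO1 | intermediate
8 | (4E)-5-iodo-4-{[(4-methoxyphenyl)methoxy]methyl}pent-4-enal | I/C=C(/COCc1ccc(OC)cc1)CCC=O | intermediate
9 | ethyl 4-(benzyloxy)-3-oxobutanoate | CCOC(=O)CC(=O)COCc1ccccc1 | starting material
10 | ethyl (3S)-4-(benzyloxy)-3-hydroxybutanoate | CCOC(=O)C[C@H](O)COCc1ccccc1 | intermediate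
11 | tert-butyl bromoacetate | BrCC(=O)OC(C)(C)C | starting material
12 | 4-tert-butyl 1-ethyl (2R)-2-[(1S)-2-(benzyloxy)-1-hydroxyethyl]butanedioate | c1ccccc1COC[C@@H](O)[C@@H](CC(=O)OC(C)(C)C)C(=O)OCC | intermediate
13 | 4-tert-butyl 1-ethyl (2R)-2-[(1S)-2-(benzyloxy)-1-[(tert-butyldimethylsilyl)oxy]ethyl]butanedioate | c1ccccc1COC[C@@H](O[Si](C)(C)C(C)(C)C)[C@@H](CC(=O)OC(C)(C)C)C(=O)OCC | intermediate
14 | tert-butyl (3S,4S)-5-(benzyloxy)-4-[(tert-butyldimethylsilyl)oxy]-3-(hydroxymethyl)pentanoate | c1ccccc1COC[C@@H](O[Si](C)(C)C(C)(C)C)[C@@H](CC(=O)OC(C)(C)C)CO | intermediate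
15 | tert-butyl (3S,4S)-5-(benzyloxy)-4-[(tert-butyldimethylsilyl)oxy]-3-{[(triethylsilyl)oxy]methyl}pentanoate | c1ccccc1COC[C@@H](O[Si](C)(C)C(C)(C)C)[C@@H](CC(=O)OC(C)(C)C)CO[Si](CC)(CC)CC | intermediate
16 | tert-butyl (3S,4S)-4-[(tert-butyldimethylsilyl)oxy]-5-hydroxy-3-{[(triethylsilyl)oxy]methyl}pentanoate | OC[C@@H](O[Si](C)(C)C(C)(C)C)[C@@H](CC(=O)OC(C)(C)C)CO[Si](CC)(CC)CC | intermediate
17 | ethyl 2-(diethoxyphosphoryl)acetate (triethyl phosphonoacetate) | CCOC(=O)CP(=O)(OCC)OCC | starting material
18 | tert-butyl (3S,4S)-4-[(tert-butyldimethylsilyl)oxy]-3-{[(triethylsilyl)oxy]methyl}-5-[(trifluoromethanesulfonyl)oxy]pentanoate | FC(F)(F)S(=O)(=O)OC[C@@H](O[Si](C)(C)C(C)(C)C)[C@@H](CC(=O)OC(C)(C)C)CO[Si](CC)(CC)CC | intermediate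
19 | 7-tert-butyl 1-ethyl (4R,5S)-4-[(tert-butyldimethylsilyl)oxy]-2-(diethoxyphosphoryl)-5-{[(triethylsilyl)oxy]methyl}heptanedioate (both C2 epimers) | CCOC(=O)C(P(=O)(OCC)OCC)C[C@@H](O[Si](C)(C)C(C)(C)C)[C@@H](CC(=O)OC(C)(C)C)CO[Si](CC)(CC)CC | intermediate
20 | 7-tert-butyl 1-ethyl (2E,4R,5S)-4-[(tert-butyldimethylsilyl)oxy]-2-[(4E)-5-iodo-4-{[(4-methoxyphenyl)methoxy]methyl}pent-4-en-1-ylidene]-5-{[(triethylsilyl)oxy]methyl}heptanedioate | I/C=C(/COCc1ccc(OC)cc1)CC/C=C(/C(=O)OCC)C[C@@H](O[Si](C)(C)C(C)(C)C)[C@@H](CC(=O)OC(C)(C)C)CO[Si](CC)(CC)CC | intermediate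
21 | tert-butyl (3S,4R,6E,10E)-4-[(tert-butyldimethylsilyl)oxy]-6-(hydroxymethyl)-11-iodo-10-{[(4-methoxyphenyl)methoxy]methyl}-3-{[(triethylsilyl)oxy]methyl}undeca-6,10-dienoate | I/C=C(/COCc1ccc(OC)cc1)CC/C=C(/CO)C[C@@H](O[Si](C)(C)C(C)(C)C)[C@@H](CC(=O)OC(C)(C)C)CO[Si](CC)(CC)CC | intermediate
22 | tert-butyl (3S,4R,6E,10E)-4-[(tert-butyldimethylsilyl)oxy]-6-{[(tert-butyldimethylsilyl)oxy]methyl}-11-iodo-10-{[(4-methoxyphenyl)methoxy]methyl}-3-{[(triethylsilyl)oxy]methyl}undeca-6,10-dienoate | I/C=C(/COCc1ccc(OC)cc1)CC/C=C(/CO[Si](C)(C)C(C)(C)C)C[C@@H](O[Si](C)(C)C(C)(C)C)[C@@H](CC(=O)OC(C)(C)C)CO[Si](CC)(CC)CC | intermediate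
23 | tert-butyl (3R,4R,6E,10E)-4-[(tert-butyldimethylsilyl)oxy]-6-{[(tert-butyldimethylsilyl)oxy]methyl}-3-formyl-11-iodo-10-{[(4-methoxyphenyl)methoxy]methyl}undeca-6,10-dienoate | I/C=C(/COCc1ccc(OC)cc1)CC/C=C(/CO[Si](C)(C)C(C)(C)C)C[C@@H](O[Si](C)(C)C(C)(C)C)[C@@H](CC(=O)OC(C)(C)C)C=O | intermediate
24 | tert-butyl 2-[(1S,2R,3E,7E,10R)-10-[(tert-butyldimethylsilyl)oxy]-8-{[(tert-butyldimethylsilyl)oxy]methyl}-2-hydroxy-4-{[(4-methoxyphenyl)methoxy]methyl}cyclodeca-3,7-dien-1-yl]acetate | O[C@@H]1/C=C(/COCc2ccc(OC)cc2)CC/C=C(/CO[Si](C)(C)C(C)(C)C)C[C@@H](O[Si](C)(C)C(C)(C)C)[C@H]1CC(=O)OC(C)(C)C | intermediate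
25 | trimethylsilyl 2-[(1R,2R,3E,7E,10R)-10-[(tert-butyldimethylsilyl)oxy]-8-{[(tert-butyldimethylsilyl)oxy]methyl}-4-{[(4-methoxyphenyl)methoxy]methyl}-2-[(trimethylsilyl)oxy]cyclodeca-3,7-dien-1-yl]acetate | C[Si](C)(C)O[C@@H]1/C=C(/COCc2ccc(OC)cc2)CC/C=C(/CO[Si](C)(C)C(C)(C)C)C[C@@H](O[Si](C)(C)C(C)(C)C)[C@H]1CC(=O)O[Si](C)(C)C | intermediate
26 | 2-[(1S,2R,3E,7E,10R)-10-[(tert-butyldimethylsilyl)oxy]-8-{[(tert-butyldimethylsilyl)oxy]methyl}-2-hydroxy-4-{[(4-methoxyphenyl)methoxy]methyl}cyclodeca-3,7-dien-1-yl]acetic acid | O[C@@H]1/C=C(/COCc2ccc(OC)cc2)CC/C=C(/CO[Si](C)(C)C(C)(C)C)C[C@@H](O[Si](C)(C)C(C)(C)C)[C@H]1CC(=O)O | intermediate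
27 | (3aS,4R,6E,10E,11aR)-4-[(tert-butyldimethylsilyl)oxy]-6-{[(tert-butyldimethylsilyl)oxy]methyl}-10-{[(4-methoxyphenyl)methoxy]methyl}-3a,4,5,8,9,11a-hexahydrocyclodeca[b]furan-2(3H)-one | C1C(=O)O[C@@H]2/C=C(/COCc3ccc(OC)cc3)CC/C=C(/CO[Si](C)(C)C(C)(C)C)C[C@@H](O[Si](C)(C)C(C)(C)C)[C@@H]12 | intermediate
28 | (3aS,4R,6E,10E,11aR)-4-[(tert-butyldimethylsilyl)oxy]-6-{[(tert-butyldimethylsilyl)oxy]methyl}-3-[(dimethylamino)methyl]-10-{[(4-methoxyphenyl)methoxy]methyl}-3a,4,5,8,9,11a-hexahydrocyclodeca[b]furan-2(3H)-one (C3 unassigned) | CN(C)CC1C(=O)O[C@@H]2/C=C(/COCc3ccc(OC)cc3)CC/C=C(/CO[Si](C)(C)C(C)(C)C)C[C@@H](O[Si](C)(C)C(C)(C)C)[C@@H]12 | intermediate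
29 | trimethylammonium iodide of 28: {(3aS,4R,6E,10E,11aR)-4-[(tert-butyldimethylsilyl)oxy]-6-{[(tert-butyldimethylsilyl)oxy]methyl}-10-{[(4-methoxyphenyl)methoxy]methyl}-2-oxo-2,3,3a,4,5,8,9,11a-octahydrocyclodeca[b]furan-3-yl}-N,N,N-trimethylmethanaminium iodide | C[N+](C)(C)CC1C(=O)O[C@@H]2/C=C(/COCc3ccc(OC)cc3)CC/C=C(/CO[Si](C)(C)C(C)(C)C)C[C@@H](O[Si](C)(C)C(C)(C)C)[C@@H]12.[I-] | intermediate
30 | (3aS,4R,6E,10E,11aR)-4-[(tert-butyldimethylsilyl)oxy]-6-{[(tert-butyldimethylsilyl)oxy]methyl}-10-{[(4-methoxyphenyl)methoxy]methyl}-3-methylidene-3a,4,5,8,9,11a-hexahydrocyclodeca[b]furan-2(3H)-one | C=C1C(=O)O[C@@H]2/C=C(/COCc3ccc(OC)cc3)CC/C=C(/CO[Si](C)(C)C(C)(C)C)C[C@@H](O[Si](C)(C)C(C)(C)C)[C@@H]12 | intermediate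
31 | (3aR,4R,6E,10E,11aR)-4-hydroxy-6-(hydroxymethyl)-10-{[(4-methoxyphenyl)methoxy]methyl}-3-methylidene-3a,4,5,8,9,11a-hexahydrocyclodeca[b]furan-2(3H)-one | C=C1C(=O)O[C@@H]2/C=C(/COCc3ccc(OC)cc3)CC/C=C(/CO)C[C@@H](O)[C@@H]12 | intermediate
32 | (3aR,4R,6E,10E,11aR)-4-hydroxy-10-{[(4-methoxyphenyl)methoxy]methyl}-3-methylidene-2-oxo-2,3,3a,4,5,8,9,11a-octahydrocyclodeca[b]furan-6-carbaldehyde | C=C1C(=O)O[C@@H]2/C=C(/COCc3ccc(OC)cc3)CC/C=C(/C=O)C[C@@H](O)[C@@H]12 | intermediate
33 | (2S)-2-methylbutanoic acid | CC[C@H](C)C(=O)O | starting material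
34 | (3aR,4R,6E,10E,11aR)-6-formyl-10-{[(4-methoxyphenyl)methoxy]methyl}-3-methylidene-2-oxo-2,3,3a,4,5,8,9,11a-octahydrocyclodeca[b]furan-4-yl (2S)-2-methylbutanoate | C=C1C(=O)O[C@@H]2/C=C(/COCc3ccc(OC)cc3)CC/C=C(/C=O)C[C@@H](OC(=O)[C@@H](C)CC)[C@@H]12 | intermediate
35 | (3aR,4R,6E,10E,11aR)-6-formyl-10-(hydroxymethyl)-3-methylidene-2-oxo-2,3,3a,4,5,8,9,11a-octahydrocyclodeca[b]furan-4-yl (2S)-2-methylbutanoate | C=C1C(=O)O[C@@H]2/C=C(/CO)CC/C=C(/C=O)C[C@@H](OC(=O)[C@@H](C)CC)[C@@H]12 | intermediate
36 | [(3aR,4R,6E,10E,11aR)-10-(acetoxymethyl)-6-formyl-3-methylidene-2-oxo-2,3,3a,4,5,8,9,11a-octahydrocyclodeca[b]furan-4-yl] (2S)-2-methylbutanoate | C=C1C(=O)O[C@@H]2/C=C(/COC(C)=O)CC/C=C(/C=O)C[C@@H](OC(=O)[C@@H](C)CC)[C@@H]12 | target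

## Step count and risks

Total: 23 steps. The longest linear sequence is 20 steps (steps 4 to 23, from keto ester 9); the aldehyde fragment 8 takes 3 steps (steps 1 to 3) and joins at step 11.

**Step 15 (key step).** The most likely failure is poor facial selectivity at the C6 aldehyde, because the conformation of the closing ten-membered ring may override the open-chain Felkin–Anh preference. Intermolecular coupling competing with cyclisation is the second concern. Fallback, from 23 back to 27: if the ring closes mainly to the wrong face, the C6-epimeric alcohol tert-butyl 2-[(1S,2S,3E,7E,10R)-10-[(tert-butyldimethylsilyl)oxy]-8-{[(tert-butyldimethylsilyl)oxy]methyl}-2-hydroxy-4-{[(4-methoxyphenyl)methoxy]methyl}cyclodeca-3,7-dien-1-yl]acetate F1 is carried on. Its ester is cleaved as in step 16 to the epimeric hydroxy acid 2-[(1S,2S,3E,7E,10R)-10-[(tert-butyldimethylsilyl)oxy]-8-{[(tert-butyldimethylsilyl)oxy]methyl}-2-hydroxy-4-{[(4-methoxyphenyl)methoxy]methyl}cyclodeca-3,7-dien-1-yl]acetic acid F2. This is closed under Mitsunobu conditions (PPh3, DIAD, THF, 0 °C), where the carboxylate displaces the activated C6 oxygen with inversion and gives lactone 27. The stereocentre is then set by an SN2 lactonisation, not by the addition.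

**Step 2.** The regiochemistry of the carbocupration may reverse: copper on the internal carbon next to the ether oxygen, followed by β-elimination to an allene. The functionalised alkylcopper may also decompose before it adds. Fallback, from 2 back to 7:
- Pd(PPh3)4-catalysed syn silylstannation of 2 with Me3SiSnBu3 should give tributyl[(1Z)-3-[(4-methoxyphenyl)methoxy]-1-(trimethylsilyl)prop-1-en-2-yl]stannane F3.
- Iodine cleaves the alkenyl–tin bond selectively to [(1Z)-2-iodo-3-[(4-methoxyphenyl)methoxy]prop-1-en-1-yl]trimethylsilane F4.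
- Negishi coupling with the zinc reagent made from 3 (Zn, LiCl; PdCl2(dppf)) gives trimethyl[(1E)-4-(1,3-dioxolan-2-yl)-2-{[(4-methoxyphenyl)methoxy]methyl}but-1-en-1-yl]silane F5.
- Iododesilylation with N-iodosuccinimide with retention returns 7.

Here the regiochemistry rests on the metal–metal addition and the geometry on two stereoretentive substitutions.

**Step 16.** Loss of the allylic silyl or PMB ethers, or ionisation at the allylic C6 position under the silyl triflate, and slow closure of the hydroxy acid are the likely problems. Fallback, from 24 back to 27: the ring is closed without any acid by deprotonating the C6 hydroxyl (KHMDS, THF, −78 → −40 °C), so that the alkoxide displaces tert-butoxide from the ester in a five-membered acyl substitution. The reaction is quenched cold to outpace migration of the C8 silyl group. No new compound arises (F0).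

**Step 11.** Incomplete E selectivity of the olefination with the α-branched phosphonate is the risk; the Z enoate would put C2 and C9 trans and could not cyclise. Fallback, from 16 (through triflate 18) back to 20: the triflate alkylates ethyl (triphenylphosphoranylidene)acetate (2 equiv, the second as base) to the stabilised ylide 7-tert-butyl 1-ethyl (4R,5S)-4-[(tert-butyldimethylsilyl)oxy]-5-{[(triethylsilyl)oxy]methyl}-2-(triphenyl-λ5-phosphanylidene)heptanedioate F6. Wittig reaction of F6 with 8 in warm toluene gives 20; α-substituted ester ylides give the E enoate with higher selectivity than the phosphonates.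

**Step 10.** Slow substitution at the β-silyloxy carbon and participation of an ester carbonyl in displacing the triflate are the risks. Fallback, from 16 back to 19, with no SN2 step:
- Oxidation of 16 with Dess–Martin periodinane gives tert-butyl (3S,4S)-4-[(tert-butyldimethylsilyl)oxy]-5-oxo-3-{[(triethylsilyl)oxy]methyl}pentanoate F7.
- Knoevenagel condensation of F7 with 17 (TiCl4, N-methylmorpholine, THF, 0 °C) gives the alkylidene phosphonoacetate 7-tert-butyl 1-ethyl 4-[(tert-butyldimethylsilyl)oxy]-2-(diethoxyphosphoryl)-5-{[(triethylsilyl)oxy]methyl}hept-2-enedioate F8.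
- Conjugate reduction of F8 with NaBH4 in EtOH gives 19.

Further compounds
F1 | step 15 | tert-butyl 2-[(1S,2S,3E,7E,10R)-10-[(tert-butyldimethylsilyl)oxy]-8-{[(tert-butyldimethylsilyl)oxy]methyl}-2-hydroxy-4-{[(4-methoxyphenyl)methoxy]methyl}cyclodeca-3,7-dien-1-yl]acetate (C6 epimer of 24) | O[C@H]1/C=C(/COCc2ccc(OC)cc2)CC/C=C(/CO[Si](C)(C)C(C)(C)C)C[C@@H](O[Si](C)(C)C(C)(C)C)[C@H]1CC(=O)OC(C)(C)C
F2 | step 15 | 2-[(1S,2S,3E,7E,10R)-10-[(tert-butyldimethylsilyl)oxy]-8-{[(tert-butyldimethylsilyl)oxy]methyl}-2-hydroxy-4-{[(4-methoxyphenyl)methoxy]methyl}cyclodeca-3,7-dien-1-yl]acetic acid (C6 epimer of 26) | O[C@H]1/C=C(/COCc2ccc(OC)cc2)CC/C=C(/CO[Si](C)(C)C(C)(C)C)C[C@@H](O[Si](C)(C)C(C)(C)C)[C@H]1CC(=O)O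
F3 | step 2 | tributyl[(1Z)-3-[(4-methoxyphenyl)methoxy]-1-(trimethylsilyl)prop-1-en-2-yl]stannane | C[Si](C)(C)/C=C(/COCc1ccc(OC)cc1)[Sn](CCCC)(CCCC)CCCC
F4 | step 2 | [(1Z)-2-iodo-3-[(4-methoxyphenyl)methoxy]prop-1-en-1-yl]trimethylsilane | C[Si](C)(C)/C=C(/COCc1ccc(OC)cc1)I
F5 | step 2 | trimethyl[(1E)-4-(1,3-dioxolan-2-yl)-2-{[(4-methoxyphenyl)methoxy]methyl}but-1-en-1-yl]silane | C[Si](C)(C)/C=C(/COCc1ccc(OC)cc1)CCC1OCCO1
F0 | step 16 | none | none
F6 | step 11 | 7-tert-butyl 1-ethyl (4R,5S)-4-[(tert-butyldimethylsilyl)oxy]-5-{[(triethylsilyl)oxy]methyl}-2-(triphenyl-λ5-phosphanylidene)heptanedioate | CCOC(=O)C(=P(c1ccccc1)(c1ccccc1)c1ccccc1)C[C@@H](O[Si](C)(C)C(C)(C)C)[C@@H](CC(=O)OC(C)(C)C)CO[Si](CC)(CC)CC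
F7 | step 10 | tert-butyl (3S,4S)-4-[(tert-butyldimethylsilyl)oxy]-5-oxo-3-{[(triethylsilyl)oxy]methyl}pentanoate | O=C[C@@H](O[Si](C)(C)C(C)(C)C)[C@@H](CC(=O)OC(C)(C)C)CO[Si](CC)(CC)CC
F8 | step 10 | 7-tert-butyl 1-ethyl 4-[(tert-butyldimethylsilyl)oxy]-2-(diethoxyphosphoryl)-5-{[(triethylsilyl)oxy]methyl}hept-2-enedioate (C8 and C7 configured as in 19, olefin isomers) | CCOC(=O)C(P(=O)(OCC)OCC)=C[C@@H](O[Si](C)(C)C(C)(C)C)[C@@H](CC(=O)OC(C)(C)C)CO[Si](CC)(CC)CC
A1 | alternative 1 | all-trans 3-[(dimethylamino)methyl]-4-{2-[2-(dimethoxymethyl)penta-2,4-dien-1-yl]-1,3-dithian-2-yl}-5-{[(tert-butyldimethylsilyl)oxy]methyl}oxolan-2-one | CN(C)C[C@@H]1C(=O)O[C@H](CO[Si](C)(C)C(C)(C)C)[C@H]1C2(SCCCS2)C/C(C(OC)OC)=C\C=C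
A2 | alternative 1 | (5S)-5-{[(tert-butyldimethylsilyl)oxy]methyl}furan-2(5H)-one | O=C1C=C[C@@H](CO[Si](C)(C)C(C)(C)C)O1
A3 | alternative 2 | C15 tert-butyldimethylsilyl ether of the deacetyl target | C=C1C(=O)O[C@@H]2/C=C(/CO[Si](C)(C)C(C)(C)C)CC/C=C(/C=O)C[C@@H](OC(=O)[C@@H](C)CC)[C@@H]12
A4 | alternative 2 | ten-membered 6-hydroxy-7-ethynyl diene with the C8 (2S)-2-methylbutanoate, the C14 aldehyde and the C15 silyl ether | O[C@@H]1/C=C(/CO[Si](C)(C)C(C)(C)C)CC/C=C(/C=O)C[C@@H](OC(=O)[C@@H](C)CC)[C@H]1C#C
A5 | alternative 3 | lactone-fused ten-membered carbocycle with C8 OTBS, C15 OPMB and the C14 dimethyl acetal | C1C(=O)O[C@@H]2/C=C(/COCc3ccc(OC)cc3)CC/C=C(/C(OC)OC)C[C@@H](O[Si](C)(C)C(C)(C)C)[C@@H]12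
A6 | alternative 3 | open-chain γ-lactone with the C4 iodoalkene on C6 and the terminal C2=C3 vinyl group | C1C(=O)O[C@H](/C=C(\I)COCc2ccc(OC)cc2)[C@H]1[C@H](O[Si](C)(C)C(C)(C)C)C/C(C(OC)OC)=C\C=C
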